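**Retrosynthetic overview**
1. Target 29 ⇒ the C10 acetate and C6 anisoate go on last; ring B (cycloheptene) comes from diene 27 by ring-closing metathesis forming C8=C9.
2. C4 tertiary carbinol ⇒ isopropylcerium addition to cyclopentanone 22, anti to the C5 side chain.
3. C5–C6 bond (key step) ⇒ intermolecular anti-selective boron aldol between the α′-enolate of cyclopentenone 16 and 3-methylbut-3-enal 18, on the ring face opposite the bulky C10 side chain.
4. Cyclopentenone 16 (ring A) ⇒ aldol condensation of 1,4-keto aldehyde 14; quaternary C1 ⇒ Fráter–Seebach methylation; C10 ⇒ Evans syn-aldol of pent-4-ynoyl oxazolidinone 4 with acrolein.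
5. Ring order: ring A (five-membered) first by aldol condensation, ring B (seven-membered) last by metathesis.

Assumption: locants C1–C10 below are the daucane locants of the target (C1 quaternary C–CH3, C4 isopropyl carbinol, C5 ring-fusion CH, C6 anisoyloxy carbon, C8=C9 alkene, C10 acetoxy carbon); the target is (3R,3aS,4S,8R,8aS) in azulene numbering.

**Step 1**
Reactants: 1 pent-4-ynoic acid; 2 (4S)-4-benzyl-1,3-oxazolidin-2-one
Product: 4 (4S)-4-benzyl-3-(pent-4-ynoyl)-1,3-oxazolidin-2-one, via pivalic mixed anhydride 3 (not isolated)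
Conditions: PivCl, Et3N, THF, −20 °C; then LiCl, 2, −20 °C → rt
Reagents that add atoms: none
Why: N-acylation of the Evans auxiliary by the mixed-anhydride method, in which the LiCl-activated oxazolidinone attacks the less hindered carbonyl of 3, and no stereocenter is formed.

**Step 2**
Reactants: 4 N-pentynoyl oxazolidinone; 5 acrolein (prop-2-enal)
Product: 7 (4S)-4-benzyl-3-[(2S,3R)-3-hydroxy-2-(prop-2-yn-1-yl)pent-4-enoyl]-1,3-oxazolidin-2-one, via dibutylboron Z-enolate 6 (not isolated)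
Conditions: Bu2BOTf, iPr2NEt, CH2Cl2, 0 °C; 5, −78 → 0 °C; pH 7 buffer, MeOH, 30% H2O2, 0 °C
Reagents that add atoms: none
Why: Evans syn-aldol reaction in which the Z-boron enolate reacts through a Zimmerman–Traxler chair on the face away from the benzyl group, fixing the carbinol C10 as R (2,3-syn adduct) while the alkyne is inert.

**Step 3**
Reactants: 7 Evans aldol adduct
Product: 8 methyl (2S,3R)-3-hydroxy-2-(prop-2-yn-1-yl)pent-4-enoate
Conditions: NaOMe (1.1 equiv), MeOH, 0 °C, 15 min; aq. NH4Cl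
Reagents that add atoms: methanol, CO
Why: Transesterification at the exocyclic imide carbonyl releases the recyclable auxiliary and leaves the C10 stereocenter untouched.

**Step 4**
Reactants: 8 β-hydroxy ester
Product: 10 methyl (2S,3R)-3-hydroxy-2-methyl-2-(prop-2-yn-1-yl)pent-4-enoate, via trilithium alkoxide enolate 9 (not isolated)
Conditions: LiN(iPr)2 (3.3 equiv), THF, −78 → −20 °C; MeI (1.5 equiv), −78 → −20 °C; aq. NH4Cl
Reagents that add atoms: iodomethane, CI
Why: Fráter–Seebach alkylation in which the chelated lithium alkoxide–enolate is methylated on the face opposite the vinyl group (methyl anti to the oxygen), so C10 sets quaternary C1 with the propargyl arm syn to oxygen, and the lithium acetylide is not alkylated without a polar cosolvent.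

**Step 5**
Reactants: 10 quaternary hydroxy ester
Product: 11 methyl (2S,3R)-3-{[tert-butyl(dimethyl)silyl]oxy}-2-methyl-2-(prop-2-yn-1-yl)pent-4-enoate
Conditions: TBSOTf, 2,6-lutidine, CH2Cl2, −78 → 0 °C
Reagents that add atoms: tert-butyldimethylsilyl trifluoromethanesulfonate, CC(C)(C)[Si](C)(C)OS(=O)(=O)C(F)(F)F
Why: Silyl ether formation with the reactive triflate protects the hindered allylic alcohol, blocks retro-aldol and creates the bulky C10 substituent used later for facial control, with no change at any stereocenter.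

**Step 6**
Reactants: 11 silyl ether ester
Product: 12 (2R,3R)-3-{[tert-butyl(dimethyl)silyl]oxy}-2-methyl-2-(prop-2-yn-1-yl)pent-4-en-1-ol
Conditions: iBu2AlH (3 equiv), CH2Cl2, −78 → 0 °C; aq. potassium sodium tartrate
Reagents that add atoms: none
Why: Aluminium hydride reduction of the neopentyl ester to the primary alcohol, with alkyne, alkene and silyl ether inert at low temperature (the descriptor at C1 changes only by priority).

**Step 7**
Reactants: 12 primary alcohol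
Product: 13 (2S,3R)-3-{[tert-butyl(dimethyl)silyl]oxy}-2-methyl-2-(prop-2-yn-1-yl)pent-4-enal
Conditions: Dess–Martin periodinane, NaHCO3, CH2Cl2, 0 °C → rt
Reagents that add atoms: none
Why: Dess–Martin oxidation gives the aldehyde, which has a quaternary α-carbon and therefore cannot epimerise or enolise.

**Step 8**
Reactants: 13 alkynyl aldehyde
Product: 14 (2S,3R)-3-{[tert-butyl(dimethyl)silyl]oxy}-2-methyl-2-(2-oxopropyl)pent-4-enal
Conditions: Ph3PAuNTf2 (2 mol %), H2O (5 equiv), 1,4-dioxane, 60 °C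
Reagents that add atoms: water, O
Why: Gold-catalysed Markovnikov hydration of the terminal alkyne (assisted by the neighbouring carbonyl oxygen) gives the methyl ketone of a 1,4-keto aldehyde without touching the vinyl group.

**Step 9**
Reactants: 14 keto aldehyde
Product: 16 (4R)-4-[(1R)-1-{[tert-butyl(dimethyl)silyl]oxy}prop-2-en-1-yl]-4-methylcyclopent-2-en-1-one, via cyclic aldol 15 (not isolated)
Conditions: KOH (0.5 equiv), EtOH, rt
Reagents that add atoms: none
Why: Intramolecular aldol condensation in which only the methyl-ketone enolate can reach the non-enolisable aldehyde through a five-membered ring, and dehydration gives the 4,4-disubstituted cyclopentenone (ring A) with both stereocenters non-enolisable.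

**Step 10**
Reactants: 17 3-methylbut-3-en-1-ol
Product: 18 3-methylbut-3-enal
Conditions: Dess–Martin periodinane, NaHCO3, CH2Cl2, 0 °C → rt; filtered through silica and used at once as a cold solution
Reagents that add atoms: none
Why: Dess–Martin oxidation under buffered, base-free conditions gives the β,γ-unsaturated aldehyde without isomerisation to the conjugated enal.

**Step 11**
Reactants: 16 cyclopentenone; 18 3-methylbut-3-enal
Product: 20 (4S,5S)-4-[(1R)-1-{[tert-butyl(dimethyl)silyl]oxy}prop-2-en-1-yl]-5-[(1S)-1-hydroxy-3-methylbut-3-en-1-yl]-4-methylcyclopent-2-en-1-one, via dicyclohexylboron dienolate 19 (not isolated)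
Conditions: (c-C6H11)2BCl, Et3N, Et2O, −78 → 0 °C; 18, −78 → −20 °C; pH 7 buffer, MeOH, 30% H2O2, 0 °C
Reagents that add atoms: none
Why: Key boron-mediated aldol reaction in which α′-enolisation is regiospecific (C1 is quaternary, C3 is sp2), the ring-locked E-enolate gives the anti aldol through a Zimmerman–Traxler chair (C6 S), and the aldehyde adds to the face opposite the bulky silyloxyallyl group on C1 (C5 S, new chain cis to the methyl group).

**Step 12**
Reactants: 20 aldol adduct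
Product: 21 (4S,5S)-4-[(1R)-1-{[tert-butyl(dimethyl)silyl]oxy}prop-2-en-1-yl]-4-methyl-5-{(1S)-3-methyl-1-[(triethylsilyl)oxy]but-3-en-1-yl}cyclopent-2-en-1-one
Conditions: TESOTf, 2,6-lutidine, CH2Cl2, −78 °C
Reagents that add atoms: triethylsilyl trifluoromethanesulfonate, CC[Si](CC)(CC)OS(=O)(=O)C(F)(F)F
Why: Low-temperature silylation of the aldol hydroxyl prevents retro-aldol and alkoxide formation in the next two steps and changes no stereocenter.

**Step 13**
Reactants: 21 silylated enone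
Product: 22 (2S,3S)-3-[(1R)-1-{[tert-butyl(dimethyl)silyl]oxy}prop-2-en-1-yl]-3-methyl-2-{(1S)-3-methyl-1-[(triethylsilyl)oxy]but-3-en-1-yl}cyclopentan-1-one
Conditions: [(Ph3P)CuH]6 (0.5 equiv), H2O (3 equiv), toluene, rt
Reagents that add atoms: none
Why: Conjugate reduction with the copper hydride hexamer (Stryker reagent) reduces only the enone C=C, leaves the isolated alkenes alone, and the copper enolate is protonated at C3 so C5 is not epimerised.

**Step 14**
Reactants: 22 cyclopentanone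
Product: 23 (1R,2S,3S)-3-[(1R)-1-{[tert-butyl(dimethyl)silyl]oxy}prop-2-en-1-yl]-3-methyl-2-{(1S)-3-methyl-1-[(triethylsilyl)oxy]but-3-en-1-yl}-1-(propan-2-yl)cyclopentan-1-ol
Conditions: anhydrous CeCl3 (3 equiv), iPrMgCl (3 equiv), THF, −78 °C; then 22, −78 → 0 °C; aq. NH4Cl
Reagents that add atoms: isopropylmagnesium chloride, CC(C)[Mg]Cl
Why: Imamoto organocerium 1,2-addition suppresses enolisation and β-hydride reduction, and the nucleophile attacks the carbonyl face anti to the adjacent C5 side chain, giving the tertiary alcohol with hydroxyl cis to that chain (C4 R).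

**Step 15**
Reactants: 23 bis-silyl tertiary alcohol
Product: 24 (1R,2S,3S)-3-[(1R)-1-{[tert-butyl(dimethyl)silyl]oxy}prop-2-en-1-yl]-2-[(1S)-1-hydroxy-3-methylbut-3-en-1-yl]-3-methyl-1-(propan-2-yl)cyclopentan-1-ol
Conditions: PPTS (0.2 equiv), MeOH/CH2Cl2 (1:1), 0 °C → rt
Reagents that add atoms: none
Why: Acid-catalysed methanolysis removes the triethylsilyl ether selectively while the hindered allylic tert-butyldimethylsilyl ether survives, with no change at any stereocenter.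

**Step 16**
Reactants: 24 diol; 25 4-methoxybenzoyl chloride
Product: 26 (1S)-1-[(1S,2R,5S)-5-[(1R)-1-{[tert-butyl(dimethyl)silyl]oxy}prop-2-en-1-yl]-2-hydroxy-5-methyl-2-(propan-2-yl)cyclopentyl]-3-methylbut-3-en-1-yl 4-methoxybenzoate
Conditions: Et3N, DMAP, CH2Cl2, 0 °C → rt
Reagents that add atoms: none
Why: DMAP-catalysed acylation of the only secondary alcohol proceeds with retention at C6, and the tertiary C4 hydroxyl does not react.

**Step 17**
Reactants: 26 silylated anisoate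
Product: 27 (1S)-1-[(1S,2R,5S)-2-hydroxy-5-[(1R)-1-hydroxyprop-2-en-1-yl]-5-methyl-2-(propan-2-yl)cyclopentyl]-3-methylbut-3-en-1-yl 4-methoxybenzoate
Conditions: HF·pyridine, pyridine, THF, 0 °C → rt
Reagents that add atoms: none
Why: Buffered fluoride desilylation frees the C10 allylic alcohol without touching the ester, the alkenes or any stereocenter.

**Step 18**
Reactants: 27 diene diol
Product: 28 (3R,3aS,4S,8R,8aS)-3,8-dihydroxy-6,8a-dimethyl-3-(propan-2-yl)-1,2,3,3a,4,5,8,8a-octahydroazulen-4-yl 4-methoxybenzoate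
Conditions: second-generation Grubbs catalyst (10 mol %), CH2Cl2 (2 mM), 40 °C
Reagents that add atoms: none
Why: Ring-closing metathesis between the vinyl carbinol and the 1,1-disubstituted alkene forms the trisubstituted C8=C9 bond and the trans-fused seven-membered ring B, the fusion being fixed by the trans C1/C5 substituents.

**Step 19**
Reactants: 28 bicyclic diol
Product: 29 (3R,3aS,4S,8R,8aS)-8-(acetyloxy)-3-hydroxy-6,8a-dimethyl-3-(propan-2-yl)-1,2,3,3a,4,5,8,8a-octahydroazulen-4-yl 4-methoxybenzoate (target)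
Conditions: Ac2O, Et3N, DMAP (cat.), CH2Cl2, rt
Reagents that add atoms: acetic anhydride, CC(=O)OC(C)=O
Why: DMAP-catalysed acetylation of the secondary allylic C10 alcohol with retention, while the tertiary C4 hydroxyl stays free, gives the target.

**Compound list**
1 | pent-4-ynoic acid | C#CCCC(=O)O | starting material
2 | (4S)-4-benzyl-1,3-oxazolidin-2-one | O=C1N[C@@H](Cc2ccccc2)CO1 | starting material
3 | 2,2-dimethylpropanoic pent-4-ynoic anhydride | C#CCCC(=O)OC(=O)C(C)(C)C | intermediate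
4 | (4S)-4-benzyl-3-(pent-4-ynoyl)-1,3-oxazolidin-2-one | C#CCCC(=O)N1[C@@H](Cc2ccccc2)COC1=O | intermediate
5 | acrolein (prop-2-enal) | C=CC=O | starting material
6 | dibutylboron (Z)-enolate of 4 | CCCCB(CCCC)O/C(=C\CC#C)N1[C@@H](Cc2ccccc2)COC1=O | intermediate
7 | (4S)-4-benzyl-3-[(2S,3R)-3-hydroxy-2-(prop-2-yn-1-yl)pent-4-enoyl]-1,3-oxazolidin-2-one | C=C[C@@H](O)[C@H](CC#C)C(=O)N1[C@@H](Cc2ccccc2)COC1=O | intermediate
8 | methyl (2S,3R)-3-hydroxy-2-(prop-2-yn-1-yl)pent-4-enoate | C=C[C@@H](O)[C@H](CC#C)C(=O)OC | intermediate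
9 | trilithium salt of 8 (alkoxide, ester enolate and acetylide) | [Li+].[Li+].[Li+].[C-]#CCC(=C([O-])OC)[C@H]([O-])C=C | intermediate
10 | methyl (2S,3R)-3-hydroxy-2-methyl-2-(prop-2-yn-1-yl)pent-4-enoate | C=C[C@@H](O)[C@](C)(CC#C)C(=O)OC | intermediate
11 | methyl (2S,3R)-3-{[tert-butyl(dimethyl)silyl]oxy}-2-methyl-2-(prop-2-yn-1-yl)pent-4-enoate | C=C[C@@H](O[Si](C)(C)C(C)(C)C)[C@](C)(CC#C)C(=O)OC | intermediate
12 | (2R,3R)-3-{[tert-butyl(dimethyl)silyl]oxy}-2-methyl-2-(prop-2-yn-1-yl)pent-4-en-1-ol | C=C[C@@H](O[Si](C)(C)C(C)(C)C)[C@](C)(CC#C)CO | intermediate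
13 | (2S,3R)-3-{[tert-butyl(dimethyl)silyl]oxy}-2-methyl-2-(prop-2-yn-1-yl)pent-4-enal | C=C[C@@H](O[Si](C)(C)C(C)(C)C)[C@](C)(CC#C)C=O | intermediate
14 | (2S,3R)-3-{[tert-butyl(dimethyl)silyl]oxy}-2-methyl-2-(2-oxopropyl)pent-4-enal | C=C[C@@H](O[Si](C)(C)C(C)(C)C)[C@](C)(CC(C)=O)C=O | intermediate
15 | (3R)-3-[(1R)-1-{[tert-butyl(dimethyl)silyl]oxy}prop-2-en-1-yl]-4-hydroxy-3-methylcyclopentan-1-one (both C4 epimers) | C=C[C@@H](O[Si](C)(C)C(C)(C)C)[C@]1(C)CC(=O)CC1O | intermediate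
16 | (4R)-4-[(1R)-1-{[tert-butyl(dimethyl)silyl]oxy}prop-2-en-1-yl]-4-methylcyclopent-2-en-1-one | C=C[C@@H](O[Si](C)(C)C(C)(C)C)[C@]1(C)CC(=O)C=C1 | intermediate
17 | 3-methylbut-3-en-1-ol | CC(=C)CCO | starting material
18 | 3-methylbut-3-enal | CC(=C)CC=O | intermediate
19 | dicyclohexylboron cross-conjugated dienolate of 16 (2-boryloxycyclopenta-1,3-diene) | C=C[C@@H](O[Si](C)(C)C(C)(C)C)[C@]1(C)C=C(OB(C2CCCCC2)C2CCCCC2)C=C1 | intermediate
20 | (4S,5S)-4-[(1R)-1-{[tert-butyl(dimethyl)silyl]oxy}prop-2-en-1-yl]-5-[(1S)-1-hydroxy-3-methylbut-3-en-1-yl]-4-methylcyclopent-2-en-1-one | C=C[C@@H](O[Si](C)(C)C(C)(C)C)[C@]1(C)[C@@H]([C@@H](O)CC(C)=C)C(=O)C=C1 | intermediate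
21 | (4S,5S)-4-[(1R)-1-{[tert-butyl(dimethyl)silyl]oxy}prop-2-en-1-yl]-4-methyl-5-{(1S)-3-methyl-1-[(triethylsilyl)oxy]but-3-en-1-yl}cyclopent-2-en-1-one | C=C[C@@H](O[Si](C)(C)C(C)(C)C)[C@]1(C)[C@@H]([C@@H](O[Si](CC)(CC)CC)CC(C)=C)C(=O)C=C1 | intermediate
22 | (2S,3S)-3-[(1R)-1-{[tert-butyl(dimethyl)silyl]oxy}prop-2-en-1-yl]-3-methyl-2-{(1S)-3-methyl-1-[(triethylsilyl)oxy]but-3-en-1-yl}cyclopentan-1-one | C=C[C@@H](O[Si](C)(C)C(C)(C)C)[C@]1(C)[C@@H]([C@@H](O[Si](CC)(CC)CC)CC(C)=C)C(=O)CC1 | intermediate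
23 | (1R,2S,3S)-3-[(1R)-1-{[tert-butyl(dimethyl)silyl]oxy}prop-2-en-1-yl]-3-methyl-2-{(1S)-3-methyl-1-[(triethylsilyl)oxy]but-3-en-1-yl}-1-(propan-2-yl)cyclopentan-1-ol | C=C[C@@H](O[Si](C)(C)C(C)(C)C)[C@]1(C)[C@@H]([C@@H](O[Si](CC)(CC)CC)CC(C)=C)[C@](O)(C(C)C)CC1 | intermediate
24 | (1R,2S,3S)-3-[(1R)-1-{[tert-butyl(dimethyl)silyl]oxy}prop-2-en-1-yl]-2-[(1S)-1-hydroxy-3-methylbut-3-en-1-yl]-3-methyl-1-(propan-2-yl)cyclopentan-1-ol | C=C[C@@H](O[Si](C)(C)C(C)(C)C)[C@]1(C)[C@@H]([C@@H](O)CC(C)=C)[C@](O)(C(C)C)CC1 | intermediate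
25 | 4-methoxybenzoyl chloride | COc1ccc(cc1)C(Cl)=O | starting material
26 | (1S)-1-[(1S,2R,5S)-5-[(1R)-1-{[tert-butyl(dimethyl)silyl]oxy}prop-2-en-1-yl]-2-hydroxy-5-methyl-2-(propan-2-yl)cyclopentyl]-3-methylbut-3-en-1-yl 4-methoxybenzoate | C=C[C@@H](O[Si](C)(C)C(C)(C)C)[C@]1(C)[C@@H]([C@@H](OC(=O)c2ccc(OC)cc2)CC(C)=C)[C@](O)(C(C)C)CC1 | intermediate
27 | (1S)-1-[(1S,2R,5S)-2-hydroxy-5-[(1R)-1-hydroxyprop-2-en-1-yl]-5-methyl-2-(propan-2-yl)cyclopentyl]-3-methylbut-3-en-1-yl 4-methoxybenzoate | C=C[C@@H](O)[C@]1(C)[C@@H]([C@@H](OC(=O)c2ccc(OC)cc2)CC(C)=C)[C@](O)(C(C)C)CC1 | intermediate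
28 | (3R,3aS,4S,8R,8aS)-3,8-dihydroxy-6,8a-dimethyl-3-(propan-2-yl)-1,2,3,3a,4,5,8,8a-octahydroazulen-4-yl 4-methoxybenzoate | COc1ccc(C(=O)O[C@H]2CC(C)=C[C@@H](O)[C@@]3(C)CC[C@@](O)(C(C)C)[C@H]23)cc1 | intermediate
29 | (3R,3aS,4S,8R,8aS)-8-(acetyloxy)-3-hydroxy-6,8a-dimethyl-3-(propan-2-yl)-1,2,3,3a,4,5,8,8a-octahydroazulen-4-yl 4-methoxybenzoate | COc1ccc(C(=O)O[C@H]2CC(C)=C[C@@H](OC(C)=O)[C@@]3(C)CC[C@@](O)(C(C)C)[C@H]23)cc1 | target

**Step count:** 19 steps in total. The longest linear sequence is 18 steps (steps 1–9 and 11–19); step 10 is a one-step side branch.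

**Three steps most likely to fail**

Step 4 (quaternary methylation). The risks are modest diastereoselectivity at the crowded α-carbon, retro-aldol of the dianion, and stray methylation of the acetylide. The fallback sets out from ester 8 and comes back to the route at ester 10; it sets the center on a rigid ring by Seebach's acetal method. Saponification (LiOH, THF/H2O) gives the hydroxy acid F1. Acetalisation with pivalaldehyde (PPTS, CH2Cl2, water removal) gives the cis-2,6-disubstituted dioxanone F2. Its lithium enolate (LiN(iPr)2, 2.2 equiv, THF, −78 °C) is methylated by MeI trans to the C6 vinyl group, giving the methylated dioxanone F3. NaOMe in MeOH then opens the acetal to 10 with the same configuration.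

Step 11 (key aldol). The risks are base-induced conjugation or self-condensation of the β,γ-unsaturated aldehyde 18 and an eroded anti/facial ratio. The fallback sets out from enone 16 and comes back at diol 24; it uses a stable aldehyde that cannot conjugate and builds the alkene afterwards. Commercial ethyl (2-methyl-1,3-dioxolan-2-yl)acetate is reduced (iBu2AlH, CH2Cl2, −78 °C) to the ketal aldehyde F4. The same boron aldol with 16 gives the aldol adduct F5, TESOTf/2,6-lutidine gives the triethylsilyl ether F6, [(Ph3P)CuH]6 gives the saturated ketone F7, and iPrMgCl/CeCl3 gives the tertiary alcohol F8. PPTS in wet acetone removes both the dioxolane and the triethylsilyl group, giving the dihydroxy methyl ketone F9. Non-basic methylenation (Zn, CH2Br2, TiCl4, THF) then gives 24.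

Step 14 (isopropyl addition). The risks are enolisation followed by loss of the β-silyloxy group, and slow or wrong-face attack because the C1 side chain crowds the face anti to the C5 chain. The fallback sets out from ketone 22 and comes back at bicyclic diol 28; it closes ring B before the addition so that the C10 substituent is tied back. Ring-closing metathesis of 22 (second-generation Hoveyda–Grubbs catalyst, toluene, 80 °C) gives the bicyclic ketone F10. iPrMgCl/CeCl3 adds from the face opposite the angular methyl and the C6 carbon, giving the bicyclic tertiary alcohol F11. PPTS/MeOH gives the bicyclic diol F12, acylation with 25 (Et3N, DMAP) gives the silylated anisoate F13, and HF·pyridine gives 28.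

**Further compounds**
F1 | step 4 | (2S,3R)-3-hydroxy-2-(prop-2-yn-1-yl)pent-4-enoic acid | C=C[C@@H](O)[C@H](CC#C)C(=O)O
F2 | step 4 | (2R,5S,6R)-2-tert-butyl-6-ethenyl-5-(prop-2-yn-1-yl)-1,3-dioxan-4-one | C=C[C@H]1O[C@@H](C(C)(C)C)OC(=O)[C@H]1CC#C
F3 | step 4 | (2R,5S,6R)-2-tert-butyl-6-ethenyl-5-methyl-5-(prop-2-yn-1-yl)-1,3-dioxan-4-one | C=C[C@H]1O[C@@H](C(C)(C)C)OC(=O)[C@@]1(C)CC#C
F4 | step 11 | (2-methyl-1,3-dioxolan-2-yl)acetaldehyde | CC1(CC=O)OCCO1
F5 | step 11 | (4S,5S)-4-[(1R)-1-{[tert-butyl(dimethyl)silyl]oxy}prop-2-en-1-yl]-5-[(1S)-1-hydroxy-2-(2-methyl-1,3-dioxolan-2-yl)ethyl]-4-methylcyclopent-2-en-1-one | C=C[C@@H](O[Si](C)(C)C(C)(C)C)[C@]1(C)[C@@H]([C@@H](O)CC2(C)OCCO2)C(=O)C=C1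
F6 | step 11 | (4S,5S)-4-[(1R)-1-{[tert-butyl(dimethyl)silyl]oxy}prop-2-en-1-yl]-4-methyl-5-{(1S)-2-(2-methyl-1,3-dioxolan-2-yl)-1-[(triethylsilyl)oxy]ethyl}cyclopent-2-en-1-one | C=C[C@@H](O[Si](C)(C)C(C)(C)C)[C@]1(C)[C@@H]([C@@H](O[Si](CC)(CC)CC)CC2(C)OCCO2)C(=O)C=C1
F7 | step 11 | (2S,3S)-3-[(1R)-1-{[tert-butyl(dimethyl)silyl]oxy}prop-2-en-1-yl]-3-methyl-2-{(1S)-2-(2-methyl-1,3-dioxolan-2-yl)-1-[(triethylsilyl)oxy]ethyl}cyclopentan-1-one | C=C[C@@H](O[Si](C)(C)C(C)(C)C)[C@]1(C)[C@@H]([C@@H](O[Si](CC)(CC)CC)CC2(C)OCCO2)C(=O)CC1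
F8 | step 11 | (1R,2S,3S)-3-[(1R)-1-{[tert-butyl(dimethyl)silyl]oxy}prop-2-en-1-yl]-3-methyl-2-{(1S)-2-(2-methyl-1,3-dioxolan-2-yl)-1-[(triethylsilyl)oxy]ethyl}-1-(propan-2-yl)cyclopentan-1-ol | C=C[C@@H](O[Si](C)(C)C(C)(C)C)[C@]1(C)[C@@H]([C@@H](O[Si](CC)(CC)CC)CC2(C)OCCO2)[C@](O)(C(C)C)CC1
F9 | step 11 | (4S)-4-[(1S,2R,5S)-5-[(1R)-1-{[tert-butyl(dimethyl)silyl]oxy}prop-2-en-1-yl]-2-hydroxy-5-methyl-2-(propan-2-yl)cyclopentyl]-4-hydroxybutan-2-one | C=C[C@@H](O[Si](C)(C)C(C)(C)C)[C@]1(C)[C@@H]([C@@H](O)CC(C)=O)[C@](O)(C(C)C)CC1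
F10 | step 14 | (3aS,4S,8R,8aS)-8-{[tert-butyl(dimethyl)silyl]oxy}-6,8a-dimethyl-4-[(triethylsilyl)oxy]-2,3a,4,5,8,8a-hexahydroazulen-3(1H)-one | CC[Si](CC)(CC)O[C@H]1CC(C)=C[C@@H](O[Si](C)(C)C(C)(C)C)[C@@]2(C)CCC(=O)[C@H]12
F11 | step 14 | (3R,3aS,4S,8R,8aS)-8-{[tert-butyl(dimethyl)silyl]oxy}-6,8a-dimethyl-3-(propan-2-yl)-4-[(triethylsilyl)oxy]-1,2,3,3a,4,5,8,8a-octahydroazulen-3-ol | CC[Si](CC)(CC)O[C@H]1CC(C)=C[C@@H](O[Si](C)(C)C(C)(C)C)[C@@]2(C)CC[C@@](O)(C(C)C)[C@H]12
F12 | step 14 | (3R,3aS,4S,8R,8aS)-8-{[tert-butyl(dimethyl)silyl]oxy}-6,8a-dimethyl-3-(propan-2-yl)-1,2,3,3a,4,5,8,8a-octahydroazulene-3,4-diol | O[C@H]1CC(C)=C[C@@H](O[Si](C)(C)C(C)(C)C)[C@@]2(C)CC[C@@](O)(C(C)C)[C@H]12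
F13 | step 14 | (3R,3aS,4S,8R,8aS)-8-{[tert-butyl(dimethyl)silyl]oxy}-3-hydroxy-6,8a-dimethyl-3-(propan-2-yl)-1,2,3,3a,4,5,8,8a-octahydroazulen-4-yl 4-methoxybenzoate | COc1ccc(cc1)C(=O)O[C@H]1CC(C)=C[C@@H](O[Si](C)(C)C(C)(C)C)[C@@]2(C)CC[C@@](O)(C(C)C)[C@H]12
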